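**Retrosynthetic overview**

1. Feature: the cyclohexa-2,4-diene ring carries the only stereocentres, C1 (quaternary: CH3 and pyranone C6) and C6 (H and the chain C7(CH3)=C8H–C9(=O)CH3), with the pyranone carbon and the chain cis. Without the C6–C7 bond, and with C4=C5 moved to C5=C6, the ring is 1,3,5-trimethylcyclohexa-2,5-diene-1-carboxylic acid, which is achiral (mirror plane through C1 and C4); pyranone C6 is its carboxyl carbon.
2. Target ⇒ (Z)-enone isomer (C7=C8 geometry corrected last) ⇒ 4-hydroxy-2-pyranone ⇒ open-chain 3,5-diketo ester. The pyranone is the last ring formed, from the carboxyl carbon and the dianion of methyl 2-methyl-3-oxopentanoate.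
3. 3,5-Diketo ester ⇒ seven-membered enol lactone (ring atoms O, C=O, C1, C6, C7, C8, C9), in which the C9 enol oxygen is acylated by the C1 carboxyl carbon. Acyl transfer to the dianion cuts this temporary link and frees the enone.
4. Enol lactone ⇒ C6–C7 disconnection by an enantioselective intramolecular Heck reaction of the (3Z)-4-iodopenta-1,3-dien-2-yl ester of the diene acid. This one step closes the lactone and sets C1 and C6.
5. Ester ⇒ diene acid chloride (from 3,5-dimethylbenzoic acid by Birch reductive methylation) + enolate of (Z)-4-iodopent-3-en-2-one (from pent-3-yn-2-one and NaI). Ring order: carbocycle, temporary lactone, pyranone.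

Key step: step 5

Locants used throughout: carbocycle C1 (quaternary) to C6 (CH); side chain C7(CH3)=C8H–C9(=O)–CH3; "carboxyl carbon" is the carbon on C1 that ends as pyranone C6.

Assumption: the sense of induction of a BINAP enantiomer cannot be carried over with confidence from six-membered closures to this seven-membered one. The enantiomer with which the cyclisation delivers the (5aS,9aS) lactone is meant.

**Route**

Step 1
Reactants: 1 3,5-dimethylbenzoic acid; 2 iodomethane
Product: 4 1,3,5-trimethylcyclohexa-2,5-diene-1-carboxylic acid, via dilithium enediolate 3 (not isolated)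
Conditions: Li (3 equiv), NH3(l)/THF, −78 °C; then MeI (excess), −78 °C to rt; cold aq HCl
Reagents that add atoms: iodomethane (compound 2), CI
Why: Birch reduction of the benzoate leaves the two methyl-bearing carbons sp2, ammonia protonates C4, and the remaining carboxylate-stabilised C1 anion is C-methylated by iodomethane (Birch reductive alkylation), which gives the achiral 2,5-diene acid with the quaternary C1 in place.

Step 2
Reactants: 4 1,3,5-trimethylcyclohexa-2,5-diene-1-carboxylic acid
Product: 5 1,3,5-trimethylcyclohexa-2,5-diene-1-carbonyl chloride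
Conditions: (COCl)2, DMF (cat.), CH2Cl2, 0 °C to rt; volatiles removed, used crude
Reagents that add atoms: oxalyl chloride, ClC(=O)C(=O)Cl
Why: Acid chloride formation through the Vilsmeier-type chloroiminium species is mild enough for the skipped diene, and the quaternary C1 can neither enolise nor aromatise.

Step 3
Reactants: 6 pent-3-yn-2-one
Product: 7 (Z)-4-iodopent-3-en-2-one
Conditions: NaI, AcOH, rt, dark
Reagents that add atoms: sodium iodide, [Na+].[I-]
Why: Conjugate hydroiodination of the ynone (iodide adds at C4, the allenol is protonated anti) should give at room temperature the kinetic (Z)-β-iodoenone with iodine cis to the acetyl group, the geometry the ring closure needs.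

Step 4
Reactants: 7 (Z)-4-iodopent-3-en-2-one; 5 1,3,5-trimethylcyclohexa-2,5-diene-1-carbonyl chloride
Product: 9 (3Z)-4-iodopenta-1,3-dien-2-yl 1,3,5-trimethylcyclohexa-2,5-diene-1-carboxylate, via potassium dienolate 8 (not isolated)
Conditions: KN(SiMe3)2, THF, −78 °C; then 5, −78 to 0 °C
Reagents that add atoms: none
Why: Kinetic deprotonation at the acetyl methyl gives the cross-conjugated potassium dienolate, and a dissociated potassium enolate meeting a hindered tertiary acyl chloride should react at oxygen (enolate O-acylation), leaving the Z-iodoalkene untouched.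

Step 5
Reactants: 9 (3Z)-4-iodopenta-1,3-dien-2-yl 1,3,5-trimethylcyclohexa-2,5-diene-1-carboxylate
Product: 10 (5aS,9aS)-5,6,8,9a-tetramethyl-3-methylidene-5a,9a-dihydro-2-benzoxepin-1(3H)-one (cis-fused)
Conditions: Pd(OAc)2 (10 mol %), BINAP (22 mol %, enantiomer giving 10), Ag3PO4 (2 equiv), NMP, 60 °C
Reagents that add atoms: none
Why: Asymmetric intramolecular Heck reaction: zerovalent palladium (formed from Pd(OAc)2 and excess BINAP) inserts into the alkenyl C–I bond with retention of the Z geometry, Ag3PO4 removes iodide to leave a cationic divalent palladium alkenyl with both phosphorus atoms bound, and syn carbopalladation of one ring alkene joins C7 to C6 and places palladium on C5; syn β-hydride elimination is then possible only from C4 or the C5 methyl (the C6 hydrogen is anti to palladium), and loss of the C4 hydrogen gives the conjugated C2=C3–C4=C5 diene, while the quaternary C1 rules out aromatisation. The closest known reaction type is the Pd(OAc)2/BINAP/silver-salt desymmetrisation of 1-substituted cyclohexa-2,5-dienes bearing a tethered alkenyl iodide or triflate, which gives cis-fused bicyclic 1,3-dienes by 5-exo or 6-exo closure; the seven-membered ring, the enol ester link and insertion into a methyl-substituted alkene are variations of it not yet tried. The lactone ring (O, C=O, C1, C6, C7, C8, C9) closes in the 7-exo-trig mode, expected over 8-endo because C6 is the unsubstituted and nearer alkene carbon. Both stereocentres arise in the single insertion event: the tether reaches only the ring face that carries the carboxyl carbon, so C1 and C6 must be cis, and the choice between the enantiotopic alkenes C5=C6 and C2=C3, and with it the absolute configuration at C1 and C6, is made by the chiral bisphosphine on the cationic palladium centre. The step thus needs enantiotopic-alkene selection (ligand), exo regioselectivity (tether length) and β-hydride loss toward C4 (conjugation, with hydridopalladium re-addition able to convert an exocyclic isomer into the diene).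

Step 6
Reactants: 10 (5aS,9aS)-5,6,8,9a-tetramethyl-3-methylidene-5a,9a-dihydro-2-benzoxepin-1(3H)-one; 11 methyl 2-methyl-3-oxopentanoate
Product: 13 methyl 2,4-dimethyl-3,5-dioxo-5-{(1S,6S)-1,3,5-trimethyl-6-[(2Z)-4-oxopent-2-en-2-yl]cyclohexa-2,4-dien-1-yl}pentanoate, via dilithium dianion 12 (not isolated)
Conditions: 11 (3 equiv), LiN(iPr)2 (6.3 equiv), THF, −78 to 0 °C; then 10, −78 to −20 °C; aq NH4Cl
Reagents that add atoms: none
Why: Claisen-type C-acylation of the β-keto ester dianion at its terminal carbon by the enol lactone, an activated ester whose leaving group is the dienolate of the (Z)-enone; that ketone stays masked as its lithium enolate until the quench, C1 is quaternary and the C6 hydrogen is not acidic in the dienolate, so both stereocentres and the Z alkene should survive.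

Step 7
Reactants: 13 methyl 2,4-dimethyl-3,5-dioxo-5-{(1S,6S)-1,3,5-trimethyl-6-[(2Z)-4-oxopent-2-en-2-yl]cyclohexa-2,4-dien-1-yl}pentanoate
Product: 14 4-hydroxy-3,5-dimethyl-6-{(1S,6S)-1,3,5-trimethyl-6-[(2Z)-4-oxopent-2-en-2-yl]cyclohexa-2,4-dien-1-yl}-2H-pyran-2-one
Conditions: DBU (2 equiv), toluene, rt; aq citric acid
Reagents that add atoms: none
Why: Base-mediated lactonisation of a 3,5-diketo ester (the enol oxygen of the C5 ketone adds to the methyl ester and methoxide leaves, 6-exo-trig addition–elimination) is the standard entry to 4-hydroxy-3,5-dimethyl-2-pyranones, and room temperature with a non-nucleophilic amidine is chosen so that the enone γ-hydrogen at ring C6 is not removed.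

Step 8
Reactants: 14 4-hydroxy-3,5-dimethyl-6-{(1S,6S)-1,3,5-trimethyl-6-[(2Z)-4-oxopent-2-en-2-yl]cyclohexa-2,4-dien-1-yl}-2H-pyran-2-one
Product: 16 2-methoxy-3,5-dimethyl-6-{(1S,6S)-1,3,5-trimethyl-6-[(2Z)-4-oxopent-2-en-2-yl]cyclohexa-2,4-dien-1-yl}-4H-pyran-4-one, via pyrylium triflate 15 (not isolated)
Conditions: MeOTf, CH2Cl2, 0 °C to rt; then aq NaHCO3
Reagents that add atoms: methyl trifluoromethanesulfonate, COS(=O)(=O)C(F)(F)F
Why: Used without base, the hard electrophile methyl triflate alkylates the neutral hydroxypyranone at the lactone carbonyl oxygen to give a 4-hydroxy-2-methoxypyrylium salt, which gives up its proton on bicarbonate work-up as the 2-methoxy-4-pyranone (the known regioselective O-methylation to α-methoxy-γ-pyranones).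

Step 9
Reactants: 16 2-methoxy-3,5-dimethyl-6-{(1S,6S)-1,3,5-trimethyl-6-[(2Z)-4-oxopent-2-en-2-yl]cyclohexa-2,4-dien-1-yl}-4H-pyran-4-one
Product: 17 2-methoxy-3,5-dimethyl-6-{(1S,6S)-1,3,5-trimethyl-6-[(2E)-4-oxopent-2-en-2-yl]cyclohexa-2,4-dien-1-yl}-4H-pyran-4-one
Conditions: I2 (5 mol %), CH2Cl2, rt, ambient light; aq Na2S2O3
Reagents that add atoms: none
Why: Iodine-catalysed alkene isomerisation (reversible iodine-atom addition and loss) equilibrates the trisubstituted enone toward the E isomer, in which acetyl lies cis to the small C7 methyl and trans to the crowded ring, and this radical path avoids a dienol, so C6 should not epimerise; residual Z isomer is separated and resubmitted.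

**Compound list**

1 | 3,5-dimethylbenzoic acid | Cc1cc(C)cc(C(=O)O)c1 | starting material
2 | iodomethane | CI | starting material
3 | dilithium (3,5-dimethylcyclohexa-2,5-dien-1-ylidene)methanediolate | [Li+].[Li+].[O-]C([O-])=C1C=C(C)CC(C)=C1 | intermediate (not isolated)
4 | 1,3,5-trimethylcyclohexa-2,5-diene-1-carboxylic acid | OC(=O)C1(C)C=C(C)CC(C)=C1 | intermediate
5 | 1,3,5-trimethylcyclohexa-2,5-diene-1-carbonyl chloride | O=C(Cl)C1(C)C=C(C)CC(C)=C1 | intermediate
6 | pent-3-yn-2-one | CC#CC(C)=O | starting material
7 | (Z)-4-iodopent-3-en-2-one | C/C(I)=C/C(C)=O | intermediate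
8 | potassium (3Z)-4-iodopenta-1,3-dien-2-olate | C=C([O-])/C=C(/C)I.[K+] | intermediate (not isolated)
9 | (3Z)-4-iodopenta-1,3-dien-2-yl 1,3,5-trimethylcyclohexa-2,5-diene-1-carboxylate | C/C(I)=C/C(=C)OC(=O)C1(C)C=C(C)CC(C)=C1 | intermediate
10 | (5aS,9aS)-5,6,8,9a-tetramethyl-3-methylidene-5a,9a-dihydro-2-benzoxepin-1(3H)-one | O=C3[C@@]2(C)C=C(C)C=C(C)[C@H]2/C(C)=C\C(=C)O3 | intermediate
11 | methyl 2-methyl-3-oxopentanoate | CCC(=O)C(C)C(=O)OC | starting material
12 | dilithium 1-methoxy-2-methylpenta-1,3-diene-1,3-diolate (dianion of 11) | [Li+].[Li+].COC([O-])=C(C)C([O-])=CC | intermediate (not isolated)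
13 | methyl 2,4-dimethyl-3,5-dioxo-5-{(1S,6S)-1,3,5-trimethyl-6-[(2Z)-4-oxopent-2-en-2-yl]cyclohexa-2,4-dien-1-yl}pentanoate (mixture at C2 and C4, keto/enol forms) | COC(=O)C(C)C(=O)C(C)C(=O)[C@@]1(C)C=C(C)C=C(C)[C@H]1/C(C)=C\C(C)=O | intermediate
14 | 4-hydroxy-3,5-dimethyl-6-{(1S,6S)-1,3,5-trimethyl-6-[(2Z)-4-oxopent-2-en-2-yl]cyclohexa-2,4-dien-1-yl}-2H-pyran-2-one | O=c1oc([C@@]2(C)C=C(C)C=C(C)[C@H]2/C(C)=C\C(C)=O)c(C)c(O)c1C | intermediate
15 | 4-hydroxy-2-methoxy-3,5-dimethyl-6-{(1S,6S)-1,3,5-trimethyl-6-[(2Z)-4-oxopent-2-en-2-yl]cyclohexa-2,4-dien-1-yl}pyrylium trifluoromethanesulfonate | COc1[o+]c([C@@]2(C)C=C(C)C=C(C)[C@H]2/C(C)=C\C(C)=O)c(C)c(O)c1C.[O-]S(=O)(=O)C(F)(F)F | intermediate (not isolated)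
16 | 2-methoxy-3,5-dimethyl-6-{(1S,6S)-1,3,5-trimethyl-6-[(2Z)-4-oxopent-2-en-2-yl]cyclohexa-2,4-dien-1-yl}-4H-pyran-4-one | COc1oc([C@@]2(C)C=C(C)C=C(C)[C@H]2/C(C)=C\C(C)=O)c(C)c(=O)c1C | intermediate
17 | 2-methoxy-3,5-dimethyl-6-{(1S,6S)-1,3,5-trimethyl-6-[(2E)-4-oxopent-2-en-2-yl]cyclohexa-2,4-dien-1-yl}-4H-pyran-4-one | COc1oc([C@@]2(C)C=C(C)C=C(C)[C@H]2/C(C)=C/C(C)=O)c(C)c(=O)c1C | target

**Step count**

Total steps: 9. Longest linear sequence: 8 steps (steps 1, 2, 4, 5, 6, 7, 8, 9 from 3,5-dimethylbenzoic acid); step 3 is the one-step side branch.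

**Steps most likely to fail**

Step 5 (Heck desymmetrisation). Three processes may go wrong. The ester has to turn into its less favoured s-cis rotamer before the crowded 7-exo insertion, so ring closure may lose to proto-deiodination or 8-endo insertion. The bulky chelated cationic complex may discriminate poorly between the two enantiotopic alkenes across a flexible seven-membered transition state. β-Hydride loss may go toward the C5 methyl. The fallback gives up catalyst control of the absolute configuration and sets out from 9. Phosphine-free conditions (Pd(OAc)2, Bu4NCl, KOAc, DMF, 60–80 °C), which tolerate hindered insertions better than a chelating bisphosphine, should give racemic cis-5,6,8,9a-tetramethyl-3-methylidene-5a,9a-dihydro-2-benzoxepin-1(3H)-one F1, the tether still enforcing the cis fusion. The enantiomers are then separated by preparative HPLC on a chiral stationary phase. The (5aS,9aS) enantiomer is compound 10, at which the route is rejoined before step 6; its configuration is to be confirmed by crystallography of a later derivative.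

Step 6 (dianion acylation). Addition of the bulky doubly methylated dianion to a carbonyl flanked by the quaternary C1 may be slow, so that proton transfer or attack on other sites takes over. The fallback replaces the acylation by an aldol addition to an aldehyde followed by oxidation, and sets out from 10. Reduction with iBu2AlH (2.2 equiv, CH2Cl2, −78 °C) should open the enol lactone and reduce the aldehyde formed, while the released ketone is protected as its aluminium enolate, giving (3Z)-4-[(1S,6S)-6-(hydroxymethyl)-2,4,6-trimethylcyclohexa-2,4-dien-1-yl]pent-3-en-2-one F2. Dess–Martin periodinane (NaHCO3, CH2Cl2) then gives (1S,6S)-1,3,5-trimethyl-6-[(2Z)-4-oxopent-2-en-2-yl]cyclohexa-2,4-diene-1-carbaldehyde F3. Addition of excess dianion 12 at −78 °C (the first equivalent enolises and thereby masks the methyl ketone) gives methyl 5-hydroxy-2,4-dimethyl-3-oxo-5-{(1S,6S)-1,3,5-trimethyl-6-[(2Z)-4-oxopent-2-en-2-yl]cyclohexa-2,4-dien-1-yl}pentanoate F4 as a diastereomer mixture. A second Dess–Martin oxidation converges on compound 13, and the route is rejoined at step 7.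

Step 4 (enol ester formation). The strong base may deprotonate the iodoenone at the γ-methyl, with loss of iodide, or the enolate may be acylated at carbon. The fallback avoids the strong base and the metal enolate, and sets out from 7 and 4. Soft enolisation of 7 (Me3SiOTf, iPr2NEt, CH2Cl2, 0 °C) should give (3Z)-4-iodo-2-(trimethylsilyloxy)penta-1,3-diene F5. Acid 4 with cyanuric fluoride and pyridine gives 1,3,5-trimethylcyclohexa-2,5-diene-1-carbonyl fluoride F6. The two are joined with catalytic Bu4N[Ph3SiF2] in THF; the fluoride-released naked enolate is acylated at oxygen, and Si–F bond formation drives the turnover. The product is compound 9, at which the route is rejoined before step 5.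

**Further compounds**

F1 | step 5 | racemic cis-5,6,8,9a-tetramethyl-3-methylidene-5a,9a-dihydro-2-benzoxepin-1(3H)-one | O=C3C2(C)C=C(C)C=C(C)C2/C(C)=C\C(=C)O3
F2 | step 6 | (3Z)-4-[(1S,6S)-6-(hydroxymethyl)-2,4,6-trimethylcyclohexa-2,4-dien-1-yl]pent-3-en-2-one | OC[C@@]1(C)C=C(C)C=C(C)[C@H]1/C(C)=C\C(C)=O
F3 | step 6 | (1S,6S)-1,3,5-trimethyl-6-[(2Z)-4-oxopent-2-en-2-yl]cyclohexa-2,4-diene-1-carbaldehyde | O=C[C@@]1(C)C=C(C)C=C(C)[C@H]1/C(C)=C\C(C)=O
F4 | step 6 | methyl 5-hydroxy-2,4-dimethyl-3-oxo-5-{(1S,6S)-1,3,5-trimethyl-6-[(2Z)-4-oxopent-2-en-2-yl]cyclohexa-2,4-dien-1-yl}pentanoate | COC(=O)C(C)C(=O)C(C)C(O)[C@@]1(C)C=C(C)C=C(C)[C@H]1/C(C)=C\C(C)=O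
F5 | step 4 | (3Z)-4-iodo-2-(trimethylsilyloxy)penta-1,3-diene | C=C(O[Si](C)(C)C)/C=C(/C)I
F6 | step 4 | 1,3,5-trimethylcyclohexa-2,5-diene-1-carbonyl fluoride | O=C(F)C1(C)C=C(C)CC(C)=C1
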